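**Plan**

Labels: oxolane ring T (O1, C2–C5), guaiacyl ring A on C2, ring B on C5, side chain Cα(OH)–Cβ(OAr)–CγH3 on the phenol oxygen of ring B, guaiacyl ring C on Cα.
Cuts: Cα–Cβ (aldol, with CγH3 read as a fully reduced carboxyl carbon); ring B O–Cβ (Williamson); C2–ring A and C2–H (aryllithium on a lactone, then hydride); ring B–C5 (arylzinc on meso-2,3-dimethylsuccinic anhydride).
Enabling feature: Cβ lies between an aryl ether oxygen and a carbon that can be carried as an imide carbonyl, and Cα is a benzylic carbinol on electron-rich ring C. Cβ is therefore the α-carbon of an aryloxyacetyl imide and Cα the formyl carbon of O-benzylvanillin, so one anti-aldol addition joins the halves and sets Cα and Cβ together.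
Forward order: anhydride → keto acid → lactone → hemiketal → ring T, then phenol release, O-alkylation, auxiliary, aldol, reduction of the helper acyl carbon to CγH3, debenzylation.
Stereochemistry: C3/C4 come from one catalytic desymmetrisation, C5 is relayed by Felkin–Anh reduction, and C2 by hydride attack on an oxocarbenium ion anti to both methyl groups. Cα/Cβ come from (R)-4-benzyloxazolidin-2-one, which also turns any residual antipode of the core into a separable diastereomer.

Key step: step 10

Assumption: the enantiomer of the TADDOL phosphoramidite is chosen to direct the aryl group to the carbonyl next to the (S)-carbon of 4, and the chelated-enolate model is taken for the facial sense in step 10. If the sense in that step is reversed, the mirror-image auxiliary is used and nothing else changes.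

**Step 1**
Reactants: 1 4-bromo-2-methoxyphenol
Product: 2 (4-bromo-2-methoxyphenoxy)triisopropylsilane
Conditions: i-Pr3SiCl, imidazole, DMF, 23 °C
Reagents that add atoms: chlorotriisopropylsilane, CC(C)[Si](Cl)(C(C)C)C(C)C
Why: Silyl ether formation on a phenol gives a group that should survive organolithium, hydride and cold BF3 steps and is orthogonal to the benzyl ethers used for rings A and C.

**Step 2**
Reactants: 3 meso-2,3-dimethylsuccinic acid
Product: 4 cis-3,4-dimethyloxolane-2,5-dione (meso anhydride)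
Conditions: AcCl, reflux, then evaporation
Reagents that add atoms: none
Why: Dehydrative cyclisation of a 1,4-diacid to the five-membered anhydride runs without base, so the cis relation of the methyl groups should be kept.

**Step 3**
Reactants: 2 (4-bromo-2-methoxyphenoxy)triisopropylsilane; 4 cis-3,4-dimethyloxolane-2,5-dione
Product: 7 (2R,3S)-4-[3-methoxy-4-(triisopropylsilyloxy)phenyl]-2,3-dimethyl-4-oxobutanoic acid, via aryllithium 5 (not isolated), via arylzinc triflate 6 (not isolated)
Conditions: 2, n-BuLi, THF, −78 °C; Zn(OTf)2, −78 → 23 °C; then 4, [Rh(cod)Cl]2 (4 mol %), TADDOL-derived N,N-dimethylphosphoramidite (8 mol %, antipode that gives (2R,3S)-7), THF, 50 °C; 1 M HCl work-up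
Reagents that add atoms: n-butyllithium, [Li]CCCC (lithium in 5 only); zinc triflate, [Zn+2].[O-]S(=O)(=O)C(F)(F)F.[O-]S(=O)(=O)C(F)(F)F (zinc and triflate in 6 only)
Why: In this rhodium-catalysed enantioselective desymmetrising acylation of a cyclic meso anhydride with an arylzinc, the chiral rhodium–phosphoramidite complex inserts into one of the two enantiotopic C(=O)–O bonds, so the ligand fixes C3 and C4 in absolute terms while their meso-derived relation is retained.

**Step 4**
Reactants: 7 keto acid
Product: 9 (3R,4S,5S)-5-[3-methoxy-4-(triisopropylsilyloxy)phenyl]-3,4-dimethyloxolan-2-one (3,4-cis-4,5-trans), via hydroxy acid 8 (not isolated)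
Conditions: LiBH(s-Bu)3 (2.5 equiv), THF, −78 °C; then 1 M HCl, 0 → 23 °C
Reagents that add atoms: none
Why: In this Felkin–Anh-controlled ketone reduction followed by lactonisation, the bulky hydride attacks anti to the CH(CH3)CO2Li branch, giving the anti (OH/CH3) alcohol that closes to the 4,5-trans lactone, which is also the more stable C5 epimer.

**Step 5**
Reactants: 9 lactone; 10 1-(benzyloxy)-4-bromo-2-methoxybenzene
Product: 12 (3R,4S,5S)-2-[4-(benzyloxy)-3-methoxyphenyl]-5-[3-methoxy-4-(triisopropylsilyloxy)phenyl]-3,4-dimethyloxolan-2-ol (hemiketal in equilibrium with its open hydroxy ketone), via aryllithium 11 (not isolated)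
Conditions: 10, n-BuLi, THF, −78 °C; then 9, −78 °C; AcOH quench at −78 °C
Reagents that add atoms: n-butyllithium, [Li]CCCC (lithium in 11 only)
Why: The 1,2-addition of an aryllithium to a γ-lactone stops at the lithium hemiketal at low temperature, and the cold acidic quench should prevent epimerisation of the methyl centre next to the latent ketone.

**Step 6**
Reactants: 12 hemiketal
Product: 14 (2S,3R,4S,5S)-2-[4-(benzyloxy)-3-methoxyphenyl]-5-[3-methoxy-4-(triisopropylsilyloxy)phenyl]-3,4-dimethyloxolane (2,3-cis-3,4-cis-4,5-trans), via oxocarbenium ion 13 (not isolated)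
Conditions: Et3SiH, BF3·OEt2, CH2Cl2, −78 °C; sat. aq. NaHCO3 at −78 °C
Reagents that add atoms: none
Why: In this ionic silane reduction of a cyclic hemiketal, BF3 ionises 12 to the planar 2-aryl oxocarbenium ion 13, which takes hydride by inside attack on the envelope with the C4 methyl pseudo-equatorial, that is on the face anti to both methyl groups, so ring A ends cis to them.

**Step 7**
Reactants: 14 silyl ether
Product: 15 (2S,3R,4S,5S)-2-[4-(benzyloxy)-3-methoxyphenyl]-5-(4-hydroxy-3-methoxyphenyl)-3,4-dimethyloxolane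
Conditions: Bu4NF, AcOH, THF, 0 °C
Reagents that add atoms: none
Why: Buffered fluoride cleavage of an aryl silyl ether frees only the ring B phenol and leaves the benzyl ether and ring T untouched.

**Step 8**
Reactants: 15 phenol; 16 bromoacetic acid
Product: 17 2-{4-[(2S,3S,4R,5S)-5-(4-benzyloxy-3-methoxyphenyl)-3,4-dimethyloxolan-2-yl]-2-methoxyphenoxy}acetic acid
Conditions: NaH (2.5 equiv), THF–DMF, 0 → 23 °C; cold 1 M HCl to pH 3
Reagents that add atoms: none
Why: In this Williamson ether synthesis the sodium phenoxide displaces bromide from sodium bromoacetate and gives the aryloxyacetic acid in one operation, bringing in Cβ and the future Cγ.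

**Step 9**
Reactants: 17 aryloxyacetic acid; 18 (R)-4-benzyloxazolidin-2-one
Product: 20 (R)-4-benzyl-3-(aryloxyacetyl)oxazolidin-2-one in which aryloxy is the ring B oxygen of the core, via mixed pivalic anhydride 19 (not isolated)
Conditions: t-BuCOCl, Et3N, THF, −20 °C; then LiCl, 18, −20 → 23 °C
Reagents that add atoms: pivaloyl chloride, CC(C)(C)C(=O)Cl (acyl group in 19 only)
Why: N-Acylation of an oxazolidinone through a mixed anhydride takes place at the less hindered aryloxyacetyl carbonyl and installs the activating and stereodirecting helper.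

**Step 10**
Reactants: 20 aryloxyacetyl imide; 21 4-(benzyloxy)-3-methoxybenzaldehyde
Product: 23 (R)-4-benzyl-3-[(2S,3S)-2-aryloxy-3-(4-benzyloxy-3-methoxyphenyl)-3-hydroxypropanoyl]oxazolidin-2-one (anti adduct), via trimethylsilyl ether 22 (not isolated)
Conditions: MgCl2 (20 mol %), Et3N, Me3SiCl, EtOAc, 23 °C; then PPTS, MeOH, 0 °C
Reagents that add atoms: chlorotrimethylsilane, C[Si](C)(C)Cl (silyl group in 22 only, lost again on methanolysis)
Why: Proposed new method: MgCl2 chelates the two imide carbonyl oxygens of 20, Et3N removes an OCH2 proton (acidified by the imide and the aryloxy oxygen) to give the chelated (Z)-magnesium enolate, this adds reversibly to the formyl carbon of 21, Me3SiCl silylates the magnesium aldolate to 22 and returns MgCl2, and mild methanolysis then gives 23. The closest known reaction type is the magnesium-halide-catalysed direct anti-aldol addition of N-propionyl and related N-alkanoyl oxazolidinones to non-enolisable aromatic aldehydes, and the new element is the aryloxy group on the enolate carbon, which should ease soft enolisation and keep the (Z) geometry because allylic strain against the auxiliary is unchanged. No ring is closed. Cβ is controlled by the auxiliary, since in the chelated enolate the benzyl group of the (R)-oxazolidinone covers one face and the aldehyde is taken up on the other, giving the (2S) imide whose descriptor becomes (R) once the acyl carbon is CH3. Cα is controlled by the anti preference of this manifold, argued from the six-membered magnesium aldolate chelate in which ring C and the aryloxy group are both equatorial only in the anti isomer, so this isomer is favoured in the reversible addition and drained by silylation. The step needs anti over syn selectivity, one enolate face and survival of the acid-labile dibenzylic ether ring T: the first two rest on the chelate and the auxiliary (the ring T stereocentres are too remote to interfere), the electron-rich non-enolisable aldehyde belongs to the favourable class for this reaction, and no strong Lewis acid is present.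

**Step 11**
Reactants: 23 anti aldol adduct
Product: 24 (1S,2R)-2-aryloxy-1-(4-benzyloxy-3-methoxyphenyl)propane-1,3-diol (erythro)
Conditions: NaBH4, THF–H2O, 0 → 23 °C
Reagents that add atoms: none
Why: Reductive cleavage of an N-acyloxazolidinone with borohydride attacks the exocyclic, aryloxy-activated carbonyl, releases the auxiliary and touches neither new stereocentre.

**Step 12**
Reactants: 24 diol
Product: 25 (2R,3S)-2-aryloxy-3-(4-benzyloxy-3-methoxyphenyl)-3-hydroxypropyl 4-methylbenzenesulfonate
Conditions: TsCl (1.1 equiv), pyridine, CH2Cl2, 0 °C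
Reagents that add atoms: 4-toluenesulfonyl chloride, Cc1ccc(cc1)S(=O)(=O)Cl
Why: Selective sulfonylation of a primary over a hindered secondary benzylic alcohol rests on the steric difference between the two hydroxyl groups.

**Step 13**
Reactants: 25 monotosylate
Product: 26 (1S,2R)-2-aryloxy-1-(4-benzyloxy-3-methoxyphenyl)propan-1-ol (bis-benzyl ether of the target)
Conditions: LiBHEt3 (4 equiv), THF, 0 → 23 °C
Reagents that add atoms: none
Why: SN2 hydride displacement of a primary tosylate turns the helper carbon into CγH3 without touching Cα or Cβ, and an oxetane formed in passing would be opened by hydride at its CH2 to the same product.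

**Step 14**
Reactants: 26 bis-benzyl ether
Product: 27 (1S,2R)-1-(4-hydroxy-3-methoxyphenyl)-2-{4-[(2S,3S,4R,5S)-5-(4-hydroxy-3-methoxyphenyl)-3,4-dimethyloxolan-2-yl]-2-methoxyphenoxy}propan-1-ol
Conditions: H2 (1 atm), 10% Pd/C, EtOAc–EtOH, 23 °C, stopped at full conversion
Reagents that add atoms: none
Why: Catalytic hydrogenolysis cleaves aryl benzyl ethers faster than the secondary benzylic alcohol or the hindered dibenzylic ether ring T, as is usual for this class of lignans.

**Compound list**

1 | 4-bromo-2-methoxyphenol | COc1cc(Br)ccc1O | starting material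
2 | (4-bromo-2-methoxyphenoxy)triisopropylsilane | COc1cc(Br)ccc1O[Si](C(C)C)(C(C)C)C(C)C | intermediate
3 | meso-2,3-dimethylsuccinic acid | OC(=O)[C@H](C)[C@H](C)C(=O)O | starting material
4 | cis-3,4-dimethyloxolane-2,5-dione | C[C@H]1C(=O)OC(=O)[C@H]1C | intermediate
5 | [3-methoxy-4-(triisopropylsilyloxy)phenyl]lithium | COc1cc([Li])ccc1O[Si](C(C)C)(C(C)C)C(C)C | intermediate
6 | [3-methoxy-4-(triisopropylsilyloxy)phenyl]zinc triflate | COc1cc([Zn]OS(=O)(=O)C(F)(F)F)ccc1O[Si](C(C)C)(C(C)C)C(C)C | intermediate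
7 | (2R,3S)-4-[3-methoxy-4-(triisopropylsilyloxy)phenyl]-2,3-dimethyl-4-oxobutanoic acid | COc1cc(C(=O)[C@@H](C)[C@@H](C)C(=O)O)ccc1O[Si](C(C)C)(C(C)C)C(C)C | intermediate
8 | (2R,3S,4S)-4-hydroxy-4-[3-methoxy-4-(triisopropylsilyloxy)phenyl]-2,3-dimethylbutanoic acid | COc1cc([C@@H](O)[C@@H](C)[C@@H](C)C(=O)O)ccc1O[Si](C(C)C)(C(C)C)C(C)C | intermediate
9 | (3R,4S,5S)-5-[3-methoxy-4-(triisopropylsilyloxy)phenyl]-3,4-dimethyloxolan-2-one | O=C1O[C@H](c2ccc(O[Si](C(C)C)(C(C)C)C(C)C)c(OC)c2)[C@@H](C)[C@H]1C | intermediate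
10 | 1-(benzyloxy)-4-bromo-2-methoxybenzene | COc1cc(Br)ccc1OCc1ccccc1 | starting material
11 | [4-(benzyloxy)-3-methoxyphenyl]lithium | COc1cc([Li])ccc1OCc1ccccc1 | intermediate
12 | hemiketal, (3R,4S,5S)-2-[4-(benzyloxy)-3-methoxyphenyl]-5-[3-methoxy-4-(triisopropylsilyloxy)phenyl]-3,4-dimethyloxolan-2-ol (C2 epimers) | COc1cc(C2(O)O[C@H](c3ccc(O[Si](C(C)C)(C(C)C)C(C)C)c(OC)c3)[C@@H](C)[C@H]2C)ccc1OCc1ccccc1 | intermediate
13 | 2-aryl oxocarbenium ion from 12 | COc1cc(C2=[O+][C@H](c3ccc(O[Si](C(C)C)(C(C)C)C(C)C)c(OC)c3)[C@@H](C)[C@H]2C)ccc1OCc1ccccc1 | intermediate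
14 | (2S,3R,4S,5S)-2-[4-(benzyloxy)-3-methoxyphenyl]-5-[3-methoxy-4-(triisopropylsilyloxy)phenyl]-3,4-dimethyloxolane | COc1cc([C@H]2O[C@H](c3ccc(O[Si](C(C)C)(C(C)C)C(C)C)c(OC)c3)[C@@H](C)[C@H]2C)ccc1OCc1ccccc1 | intermediate
15 | (2S,3R,4S,5S)-2-[4-(benzyloxy)-3-methoxyphenyl]-5-(4-hydroxy-3-methoxyphenyl)-3,4-dimethyloxolane | COc1cc([C@H]2O[C@H](c3ccc(O)c(OC)c3)[C@@H](C)[C@H]2C)ccc1OCc1ccccc1 | intermediate
16 | bromoacetic acid | OC(=O)CBr | starting material
17 | aryloxyacetic acid of 15 (ring B O–CH2CO2H) | COc1cc([C@H]2O[C@H](c3ccc(OCC(=O)O)c(OC)c3)[C@@H](C)[C@H]2C)ccc1OCc1ccccc1 | intermediate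
18 | (R)-4-benzyloxazolidin-2-one | O=C1N[C@H](Cc2ccccc2)CO1 | starting material
19 | mixed anhydride of 17 with pivalic acid | COc1cc([C@H]2O[C@H](c3ccc(OCC(=O)OC(=O)C(C)(C)C)c(OC)c3)[C@@H](C)[C@H]2C)ccc1OCc1ccccc1 | intermediate
20 | (R)-4-benzyl-3-(aryloxyacetyl)oxazolidin-2-one of 17 | COc1cc([C@H]2O[C@H](c3ccc(OCC(=O)N4[C@H](Cc5ccccc5)COC4=O)c(OC)c3)[C@@H](C)[C@H]2C)ccc1OCc1ccccc1 | intermediate
21 | 4-(benzyloxy)-3-methoxybenzaldehyde | COc1cc(C=O)ccc1OCc1ccccc1 | starting material
22 | (2S,3S) anti adduct as its Cα trimethylsilyl ether | COc1cc([C@H]2O[C@H](c3ccc(O[C@H](C(=O)N4[C@H](Cc5ccccc5)COC4=O)[C@@H](O[Si](C)(C)C)c4ccc(OCc5ccccc5)c(OC)c4)c(OC)c3)[C@@H](C)[C@H]2C)ccc1OCc1ccccc1 | intermediate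
23 | (2S,3S) anti aldol adduct on the (R)-auxiliary | COc1cc([C@H]2O[C@H](c3ccc(O[C@H](C(=O)N4[C@H](Cc5ccccc5)COC4=O)[C@@H](O)c4ccc(OCc5ccccc5)c(OC)c4)c(OC)c3)[C@@H](C)[C@H]2C)ccc1OCc1ccccc1 | intermediate
24 | (1S,2R) erythro 1,3-diol | COc1cc([C@H]2O[C@H](c3ccc(O[C@H](CO)[C@@H](O)c4ccc(OCc5ccccc5)c(OC)c4)c(OC)c3)[C@@H](C)[C@H]2C)ccc1OCc1ccccc1 | intermediate
25 | (2R,3S) primary monotosylate | COc1cc([C@H]2O[C@H](c3ccc(O[C@H](COS(=O)(=O)c4ccc(C)cc4)[C@@H](O)c4ccc(OCc5ccccc5)c(OC)c4)c(OC)c3)[C@@H](C)[C@H]2C)ccc1OCc1ccccc1 | intermediate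
26 | bis-benzyl ether of the target, (1S,2R) erythro | COc1cc([C@H]2O[C@H](c3ccc(O[C@H](C)[C@@H](O)c4ccc(OCc5ccccc5)c(OC)c4)c(OC)c3)[C@@H](C)[C@H]2C)ccc1OCc1ccccc1 | intermediate
27 | CNP0171079.3 | COc1cc([C@H]2O[C@H](c3ccc(O[C@H](C)[C@@H](O)c4ccc(O)c(OC)c4)c(OC)c3)[C@@H](C)[C@H]2C)ccc1O | target

**Step count**

Total step count: 14.
Longest linear sequence: 13 (steps 1 and 3–14).

**Steps most likely to fail**

**1. Step 10.** Anti selectivity could erode if the aryloxy oxygen competes with the ring carbonyl for magnesium and changes the chelate. The catalytic cycle could also stall at the silylation.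

The fallback sets out from 17 and returns at 26.
- Acid 17 is activated as the same mixed anhydride 19 and coupled with (S)-4-benzyloxazolidin-2-one to give the (S)-auxiliary imide F1.
- An Evans syn-aldol addition (n-Bu2BOTf, i-Pr2NEt, CH2Cl2, −78 → 0 °C, then 21) has direct precedent on aryloxyacetyl imides. It sets Cβ correctly and gives the (2S,3R) syn adduct F2.
- NaBH4 in THF–H2O gives the threo diol F3.
- TsCl in pyridine gives the threo monotosylate F4.
- LiBHEt3 gives the threo alcohol F5.
- Cα is then corrected. Dess–Martin periodinane gives the α-aryloxy ketone F6.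
- Chelation-controlled reduction with Zn(BH4)2 in Et2O at −78 °C follows. Zinc is held between the ketone oxygen and the aryl ether oxygen, and hydride enters past the Cβ hydrogen, which should give the erythro alcohol 26.

**2. Step 3.** The two enantiotopic carbonyl groups might be discriminated incompletely. The bulky, electron-rich arylzinc might also transmetalate slowly and suffer protodemetalation.

The fallback sets out from 4 and returns at 9.
- Cinchona-alkaloid-mediated methanolysis of 4 (quinine, MeOH, toluene, −55 °C; quinidine if the sense is opposite) gives the hemiester F7.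
- EtSH with DCC and catalytic DMAP gives the thioester F8.
- A Fukuyama coupling with arylzinc 6 (PdCl2(PPh3)2, THF–toluene, 23 °C) gives the keto ester F9.
- LiBH(s-Bu)3 at −78 °C gives the hydroxy ester F10, which closes to lactone 9 with catalytic TsOH.

**3. Step 6.** The kinetic 2,3-cis product could drift to the more stable 2,3-trans isomer by Lewis-acid opening of the benzylic C2–O bond. The C3 configuration could also be lost by proton loss from the oxocarbenium ion.

The fallback sets out from 12 and returns at 14.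
- PhSH with catalytic BF3·OEt2 in CH2Cl2 at −78 °C gives the mixed O,S-ketal F11.
- Radical desulfurisation (n-Bu3SnH, Et3B, air, toluene, 0 → 23 °C) passes through a planar benzylic α-oxy radical that should take hydrogen from the stannane on the face anti to both methyl groups.
- Product 14 therefore forms under neutral conditions and never meets a Lewis acid.

**Further compounds**

F1 | step 10 | (S)-4-benzyl-3-(aryloxyacetyl)oxazolidin-2-one of 17 | COc1cc([C@H]2O[C@H](c3ccc(OCC(=O)N4[C@@H](Cc5ccccc5)COC4=O)c(OC)c3)[C@@H](C)[C@H]2C)ccc1OCc1ccccc1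
F2 | step 10 | (2S,3R) syn aldol adduct on the (S)-auxiliary | COc1cc([C@H]2O[C@H](c3ccc(O[C@H](C(=O)N4[C@@H](Cc5ccccc5)COC4=O)[C@H](O)c4ccc(OCc5ccccc5)c(OC)c4)c(OC)c3)[C@@H](C)[C@H]2C)ccc1OCc1ccccc1
F3 | step 10 | (1R,2R) threo 1,3-diol | COc1cc([C@H]2O[C@H](c3ccc(O[C@H](CO)[C@H](O)c4ccc(OCc5ccccc5)c(OC)c4)c(OC)c3)[C@@H](C)[C@H]2C)ccc1OCc1ccccc1
F4 | step 10 | (2R,3R) threo primary monotosylate | COc1cc([C@H]2O[C@H](c3ccc(O[C@H](COS(=O)(=O)c4ccc(C)cc4)[C@H](O)c4ccc(OCc5ccccc5)c(OC)c4)c(OC)c3)[C@@H](C)[C@H]2C)ccc1OCc1ccccc1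
F5 | step 10 | (1R,2R) threo alcohol, Cα epimer of 26 | COc1cc([C@H]2O[C@H](c3ccc(O[C@H](C)[C@H](O)c4ccc(OCc5ccccc5)c(OC)c4)c(OC)c3)[C@@H](C)[C@H]2C)ccc1OCc1ccccc1
F6 | step 10 | (R)-2-aryloxy-1-(4-benzyloxy-3-methoxyphenyl)propan-1-one | COc1cc([C@H]2O[C@H](c3ccc(O[C@H](C)C(=O)c4ccc(OCc5ccccc5)c(OC)c4)c(OC)c3)[C@@H](C)[C@H]2C)ccc1OCc1ccccc1
F7 | step 3 | (2S,3R)-4-methoxy-2,3-dimethyl-4-oxobutanoic acid | OC(=O)[C@@H](C)[C@@H](C)C(=O)OC
F8 | step 3 | methyl (2R,3S)-4-(ethylsulfanyl)-2,3-dimethyl-4-oxobutanoate | CCSC(=O)[C@@H](C)[C@@H](C)C(=O)OC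
F9 | step 3 | methyl (2R,3S)-4-[3-methoxy-4-(triisopropylsilyloxy)phenyl]-2,3-dimethyl-4-oxobutanoate | COc1cc(C(=O)[C@@H](C)[C@@H](C)C(=O)OC)ccc1O[Si](C(C)C)(C(C)C)C(C)C
F10 | step 3 | methyl (2R,3S,4S)-4-hydroxy-4-[3-methoxy-4-(triisopropylsilyloxy)phenyl]-2,3-dimethylbutanoate | COc1cc([C@@H](O)[C@@H](C)[C@@H](C)C(=O)OC)ccc1O[Si](C(C)C)(C(C)C)C(C)C
F11 | step 6 | mixed O,S-ketal, 2-phenylsulfanyl analogue of 12 (C2 epimers) | COc1cc(C2(Sc3ccccc3)O[C@H](c3ccc(O[Si](C(C)C)(C(C)C)C(C)C)c(OC)c3)[C@@H](C)[C@H]2C)ccc1OCc1ccccc1
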